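**Strategy.** The benzene ring of the target is built de novo. The hydroxyl-bearing carbons C3 and C4 come from dimethyl oxalate. The bromine-bearing carbons C2 and C5 come from the two α-carbons of an adipate whose C3 already carries the CH2SO2Me arm (ring C1). One double Claisen condensation forms C2–C3 and C4–C5 and closes the six-membered carbocycle as a 2,3-dioxocyclohexane-1,4-dicarboxylate. The exploited feature is the Br–C2–C3(OH)–C4(OH)–C5–Br sequence of the catechol ring: each ester ends up ortho to a phenol and is later replaced by bromine through ipso-bromodecarboxylation. The precursor is racemic dimethyl 3-(methylsulfonylmethyl)hexanedioate, obtained by oxidative cleavage of a 4-substituted cyclohexene.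

Key step: step 5

Remark: the target has no stereocentre or other stereogenic element, so there is no enantiomer to select; racemic 1 is used and the stereocentre it passes on is erased on aromatisation in step 6.

**Step 1**
Reactants: 1 3-cyclohexene-1-methanol (racemic)
Product: 2 cyclohex-3-en-1-ylmethyl methanesulfonate
Conditions: MsCl (1.2 equiv), Et3N (1.5 equiv), CH2Cl2, 0 °C
Reagents that add atoms: methanesulfonyl chloride, CS(=O)(=O)Cl
Why: Mesylation (O-sulfonylation) of an unhindered primary alcohol is fast at 0 °C and leaves the isolated ring alkene untouched.

**Step 2**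
Reactants: 2 cyclohex-3-en-1-ylmethyl methanesulfonate; 3 sodium methanesulfinate
Product: 4 4-(methylsulfonylmethyl)cyclohex-1-ene
Conditions: MeSO2Na (1.5 equiv), DMF, 90 °C
Reagents that add atoms: none
Why: SN2 alkylation of the ambident sulfinate at sulfur by the primary mesylate in a dipolar aprotic solvent should give the sulfone directly, the β-branching only slowing the displacement and the remote alkene taking no part.

**Step 3**
Reactants: 4 4-(methylsulfonylmethyl)cyclohex-1-ene
Product: 6 3-(methylsulfonylmethyl)hexanedioic acid, via secondary ozonide 5 (not isolated)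
Conditions: O3, CH2Cl2, −78 °C; then HCO2H, 30% aq. H2O2, 25 → 90 °C
Reagents that add atoms: ozone, [O-][O+]=O; hydrogen peroxide, OO
Why: Criegee ozonolysis cleaves the only C=C bond to the secondary ozonide, and oxidative work-up with performic acid formed in situ carries both carbons to carboxylic acids, while the sulfone is already at its highest oxidation level.

**Step 4**
Reactants: 6 3-(methylsulfonylmethyl)hexanedioic acid
Product: 7 dimethyl 3-(methylsulfonylmethyl)hexanedioate
Conditions: MeOH, H2SO4 (cat.), reflux
Reagents that add atoms: methanol, CO
Why: Fischer esterification in excess methanol should convert both aliphatic acids to methyl esters, which match the alkoxide base and the oxalate of step 5 so that no ester scrambling can occur there.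

**Step 5**
Reactants: 7 dimethyl 3-(methylsulfonylmethyl)hexanedioate; 8 dimethyl oxalate
Product: 11 dimethyl 5-(methylsulfonylmethyl)-2,3-dioxocyclohexane-1,4-dicarboxylate, via open-chain oxalyl triester 9 (not isolated), via disodium dienolate 10 (not isolated)
Conditions: 7 added slowly to NaOMe (2.5 equiv) and (CO2Me)2 (1.05 equiv), MeOH–THF, 0 °C → reflux; then cold 1 M HCl
Reagents that add atoms: none
Why: Methoxide generates an ester enolate of 7 that attacks dimethyl oxalate in a crossed Claisen condensation to give 9 (drawn with the less hindered α-carbon acylated first; the other order converges), whose second ester enolate adds to the remaining oxalyl ester carbonyl and expels methoxide, after which double deprotonation gives dienolate 10 and acid returns 11, expected to exist mainly as its bis-enol. The closest known reaction type is the alkoxide-mediated condensation of dialkyl adipates with dialkyl oxalates to 2,3-dioxocyclohexane-1,4-dicarboxylates. The one ring is closed in the 6-exo-trig mode (Dieckmann closure), the attacked C=O lying outside the forming six-membered ring. No stereocentre has to be controlled, because C1 and C4 are enolised and the racemic C5 centre inherited from 7 disappears on aromatisation. The step needs C-acylation at the two ester α-CH2 groups in preference to the sulfone α-positions and to 5-exo self-Dieckmann closure of the adipate; this should be secured because esters are the stronger carbon acids under methoxide, every acyl transfer is reversible, and only the six-membered product can be deprotonated twice to a chelated, sparingly soluble disodium salt that draws the equilibria to 10.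

**Step 6**
Reactants: 11 dimethyl 5-(methylsulfonylmethyl)-2,3-dioxocyclohexane-1,4-dicarboxylate
Product: 12 dimethyl 2,3-dihydroxy-5-(methylsulfonylmethyl)benzene-1,4-dicarboxylate
Conditions: Br2 (1.05 equiv), CHCl3, 0 °C → reflux
Reagents that add atoms: none
Why: Bromination of an enolised β-keto ester carbon followed by loss of HBr and tautomerisation (bromination–dehydrobromination aromatisation of a cyclohexane-1,2-dione) should give the hydrogen-bonded catechol diester, and any extra bromination at the remaining ring CH would be harmless because that carbon bears bromine in the target.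

**Step 7**
Reactants: 12 dimethyl 2,3-dihydroxy-5-(methylsulfonylmethyl)benzene-1,4-dicarboxylate
Product: 14 2,3-dihydroxy-5-(methylsulfonylmethyl)benzene-1,4-dicarboxylic acid, via tetrasodium salt 13 (not isolated)
Conditions: NaOH (6 equiv), H2O–MeOH, reflux, N2; then 6 M HCl to pH 1, 0 °C
Reagents that add atoms: sodium hydroxide, [Na+].[OH-]
Why: Saponification (hydroxide acyl substitution) of the two aryl methyl esters under nitrogen, which keeps the catecholate from air oxidation, followed by acidification should precipitate the diacid with the sulfone untouched.

**Step 8**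
Reactants: 14 2,3-dihydroxy-5-(methylsulfonylmethyl)benzene-1,4-dicarboxylic acid
Product: 15 3,4,6-tribromo-5-(methylsulfonylmethyl)benzene-1,2-diol (target)
Conditions: Br2 (3.3 equiv), AcOH–H2O, 25 → 50 °C, dark; then aq. NaHSO3
Reagents that add atoms: bromine, BrBr
Why: Electrophilic bromination at the free ring CH para to a hydroxyl, plus two ipso-bromodecarboxylations at the carboxyl-bearing carbons ortho to the hydroxyls (ipso attack, then loss of CO2 from the cyclohexadienone σ-complex, as known for ortho- and para-hydroxybenzoic acids in aqueous bromine), should deliver the tribromocatechol, the bisulfite work-up reducing any o-quinone back to the catechol.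

**Compound list**
1 | 3-cyclohexene-1-methanol (racemic) | OCC1CCC=CC1 | starting material
2 | cyclohex-3-en-1-ylmethyl methanesulfonate (racemic) | CS(=O)(=O)OCC1CCC=CC1 | intermediate
3 | sodium methanesulfinate | CS(=O)[O-].[Na+] | starting material
4 | 4-(methylsulfonylmethyl)cyclohex-1-ene (racemic) | CS(=O)(=O)CC1CCC=CC1 | intermediate
5 | 3-(methylsulfonylmethyl)-7,8,9-trioxabicyclo[4.2.1]nonane (secondary ozonide, stereoisomer mixture, not isolated) | CS(=O)(=O)CC1CCC2OOC(C1)O2 | intermediate
6 | 3-(methylsulfonylmethyl)hexanedioic acid (racemic) | OC(=O)CCC(CS(C)(=O)=O)CC(=O)O | intermediate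
7 | dimethyl 3-(methylsulfonylmethyl)hexanedioate (racemic) | COC(=O)CCC(CS(C)(=O)=O)CC(=O)OC | intermediate
8 | dimethyl oxalate | COC(=O)C(=O)OC | starting material
9 | dimethyl 3-(methoxycarbonyl)-5-(methylsulfonylmethyl)-2-oxoheptanedioate (present as its sodium enolate, diastereomer mixture, not isolated) | COC(=O)C(=O)C(C(=O)OC)CC(CS(C)(=O)=O)CC(=O)OC | intermediate
10 | disodium 1,4-bis(methoxycarbonyl)-5-(methylsulfonylmethyl)cyclohexa-1,3-diene-2,3-diolate (racemic, not isolated) | COC(=O)C1=C([O-])C([O-])=C(C(=O)OC)C(CS(C)(=O)=O)C1.[Na+].[Na+] | intermediate
11 | dimethyl 5-(methylsulfonylmethyl)-2,3-dioxocyclohexane-1,4-dicarboxylate (drawn as diketone; enolisable centres undefined, racemic at C5) | COC(=O)C1CC(CS(C)(=O)=O)C(C(=O)OC)C(=O)C1=O | intermediate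
12 | dimethyl 2,3-dihydroxy-5-(methylsulfonylmethyl)benzene-1,4-dicarboxylate | COC(=O)c1cc(CS(C)(=O)=O)c(C(=O)OC)c(O)c1O | intermediate
13 | tetrasodium 2,3-dioxido-5-(methylsulfonylmethyl)benzene-1,4-dicarboxylate (not isolated) | CS(=O)(=O)Cc1cc(C(=O)[O-])c([O-])c([O-])c1C(=O)[O-].[Na+].[Na+].[Na+].[Na+] | intermediate
14 | 2,3-dihydroxy-5-(methylsulfonylmethyl)benzene-1,4-dicarboxylic acid | CS(=O)(=O)Cc1cc(C(=O)O)c(O)c(O)c1C(=O)O | intermediate
15 | 3,4,6-tribromo-5-(methylsulfonylmethyl)benzene-1,2-diol (achiral) | CS(=O)(=O)Cc1c(Br)c(O)c(O)c(Br)c1Br | target

**Step count and risks**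
Total steps: 8. Longest linear sequence: 8 steps (1 → 15).

Steps most likely to fail:

1. Step 5. Oxalylation at the sulfone α-carbons, or self-Dieckmann closure of the adipate to a cyclopentanone, may divert material before the six-membered dienolate can form. The fallback keeps the oxalate annulation but removes the acidic sulfone from it and installs the sulfone afterwards. Setting out from dimethyl oxalate 8, the same methoxide condensation would be run with purchased dimethyl 3-methylhexanedioate F1 to give dimethyl 5-methyl-2,3-dioxocyclohexane-1,4-dicarboxylate F2. Bromine aromatisation would give dimethyl 2,3-dihydroxy-5-methylbenzene-1,4-dicarboxylate F3, and acetylation (Ac2O, pyridine) would give dimethyl 2,3-diacetoxy-5-methylbenzene-1,4-dicarboxylate F4. Wohl–Ziegler bromination (NBS, AIBN, PhCF3, reflux) would give dimethyl 2,3-diacetoxy-5-(bromomethyl)benzene-1,4-dicarboxylate F5. Displacement with sodium methanesulfinate 3 (DMF, 25 °C) would give dimethyl 2,3-diacetoxy-5-(methylsulfonylmethyl)benzene-1,4-dicarboxylate F6. Global saponification (NaOH, then HCl) would remove both acetates and both methyl esters and rejoin the route at diacid 14.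

2. Step 8. The second ipso-substitution may stall on the ring once it is deactivated by bromine, or the catechol may be over-oxidised. The fallback separates decarboxylation from bromination. Setting out from diacid 14, classical copper-mediated protodecarboxylation (Cu powder, quinoline, about 200 °C, N2) would give 4-(methylsulfonylmethyl)benzene-1,2-diol F7. Ordinary exhaustive electrophilic bromination of its three free ring positions, each ortho or para to a hydroxyl (Br2, AcOH, 25 °C, bisulfite work-up), would then give target 15.

3. Step 2. Bimolecular substitution at the β-branched primary carbon may be slow, and the ambident sulfinate may alkylate at oxygen. The fallback uses a stronger sulfur nucleophile and adjusts the oxidation level afterwards. Setting out from mesylate 2, sodium thiomethoxide (DMF, 25 °C) would give 4-(methylsulfanylmethyl)cyclohex-1-ene F8. Oxone (MeOH–H2O, 0 → 25 °C) should oxidise sulfur to the sulfone without touching the isolated alkene, returning to the route at sulfone 4.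

**Further compounds**
F1 | step 5 | dimethyl 3-methylhexanedioate (purchased, racemic) | COC(=O)CCC(C)CC(=O)OC
F2 | step 5 | dimethyl 5-methyl-2,3-dioxocyclohexane-1,4-dicarboxylate | COC(=O)C1CC(C)C(C(=O)OC)C(=O)C1=O
F3 | step 5 | dimethyl 2,3-dihydroxy-5-methylbenzene-1,4-dicarboxylate | COC(=O)c1cc(C)c(C(=O)OC)c(O)c1O
F4 | step 5 | dimethyl 2,3-diacetoxy-5-methylbenzene-1,4-dicarboxylate | COC(=O)c1cc(C)c(C(=O)OC)c(OC(C)=O)c1OC(C)=O
F5 | step 5 | dimethyl 2,3-diacetoxy-5-(bromomethyl)benzene-1,4-dicarboxylate | COC(=O)c1cc(CBr)c(C(=O)OC)c(OC(C)=O)c1OC(C)=O
F6 | step 5 | dimethyl 2,3-diacetoxy-5-(methylsulfonylmethyl)benzene-1,4-dicarboxylate | COC(=O)c1cc(CS(C)(=O)=O)c(C(=O)OC)c(OC(C)=O)c1OC(C)=O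
F7 | step 8 | 4-(methylsulfonylmethyl)benzene-1,2-diol | CS(=O)(=O)Cc1ccc(O)c(O)c1
F8 | step 2 | 4-(methylsulfanylmethyl)cyclohex-1-ene (racemic) | CSCC1CCC=CC1
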